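**Plan**

- Feature: ring B of the flavanone (C4a, C5, C6, C7, C8, C8a) is a fully substituted phloroglucinol whose three oxygens have different fates, and C8 bears the CH(i-Pr) methine that links it to ring A (the methoxy-trimethyl cyclohexadienone). C8 and C7 can therefore be the two carbons of a siloxyalkyne already attached to that methine, with C8a, C6, C5 and C4a supplied by a 3-alkoxy-2-methylcyclobutenone.
- Retrosynthesis: ring C (the pyranone) is cut at O1–C2 and C4–C4a, ring B at C8–C8a and C6–C7, then the alkyne–methine bond (conjugate alkynylation) and the methine–ring A bond (Knoevenagel condensation).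
- Forward order: ring A by dearomatising C-methylation of a phloroglucinol ester, then the side chain and the siloxyalkyne, ring B by benzannulation, ring C by Mitsunobu etherification and Friedel–Crafts acylation, then deprotection.
- Stereochemistry: the methine (R) is set by a rhodium/DTBM-SEGPHOS-catalysed conjugate alkynylation and carried through unchanged; C2 (S) comes from methyl (R)-3-hydroxy-3-phenylpropanoate by Mitsunobu inversion.

Key step: step 11

Assumption: O-benzylation of the ring A enol is taken to occur at the oxygen beside the gem-dimethyl carbon (cross-conjugated dienone); the regioisomeric benzyl ether would pass through the same steps and converge at the final hydrogenolysis.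
Assumption: DTBM-SEGPHOS is used as the ligand enantiomer that delivers the alkynyl group to the face leading to the (R)-methine of the target.
Assumption: ketene is generated immediately before use by pyrolysis of acetone and is treated as a stock reagent.

**Route**

Step 1
Reactants: 1 methyl 2,6-dihydroxy-4-methoxybenzoate
Product: 2 methyl 2-hydroxy-4-methoxy-3,3,5-trimethyl-6-oxocyclohexa-1,4-diene-1-carboxylate
Conditions: NaOMe (3.1 equiv), MeI (3.3 equiv), MeOH, 0 °C → reflux
Reagents that add atoms: iodomethane, CI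
Why: Dearomatising C-alkylation of a phloroglucinol-type phenolate, in which the ester blocks C1 so that the three methyl groups should enter at the two equivalent carbons flanking the methoxy group, the third one breaking aromaticity.

Step 2
Reactants: 2 methyl 2-hydroxy-4-methoxy-3,3,5-trimethyl-6-oxocyclohexa-1,4-diene-1-carboxylate
Product: 4 3-hydroxy-5-methoxy-4,4,6-trimethylcyclohexa-2,5-dien-1-one (ring A enol), via carboxylic acid 3 (not isolated)
Conditions: KOH (3 M aq), MeOH, reflux; then 2 M HCl to pH 3, 0 → 40 °C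
Reagents that add atoms: none
Why: Saponification followed by decarboxylation of the resulting vinylogous β-keto acid, the usual de-esterification of a 2-carbomethoxy-1,3-dione, with basic hydrolysis and only brief cold acid chosen to spare the methyl enol ether.

Step 3
Reactants: 4 ring A enol; 5 isobutyraldehyde
Product: 7 5-methoxy-4,6,6-trimethyl-2-(2-methylpropylidene)cyclohex-4-ene-1,3-dione (E/Z mixture), via Mannich base 6 (not isolated)
Conditions: piperidine (1.1 equiv), CH2Cl2, 0 °C → rt; then 1 M HCl
Reagents that add atoms: none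
Why: Knoevenagel condensation through the piperidine Mannich base, the standard access to isobutylidene β-triketones, which should work here because C2 is the only nucleophilic carbon of the fully substituted ring and acid expels the amine.

Step 4
Reactants: 7 5-methoxy-4,6,6-trimethyl-2-(2-methylpropylidene)cyclohex-4-ene-1,3-dione; 8 (triisopropylsilyl)acetylene
Product: 9 3-hydroxy-5-methoxy-4,4,6-trimethyl-2-[(3S)-4-methyl-1-(triisopropylsilyl)pent-1-yn-3-yl]cyclohexa-2,5-dien-1-one
Conditions: [Rh(OAc)(C2H4)2]2 (2.5 mol %), DTBM-SEGPHOS (6 mol %, enantiomer selected for the 3S product), 8 (2 equiv), 1,4-dioxane, 60 °C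
Reagents that add atoms: none
Why: Rhodium-catalysed asymmetric conjugate alkynylation, in which an alkynylrhodium species (monovalent rhodium) adds to the doubly activated alkene while the bulky silyl group suppresses alkyne dimerisation, and the bisphosphine selects one face of the β-carbon to set the methine centre, both geometric isomers of 7 being expected to converge because the two carbonyl flanks are nearly alike at the reacting alkene.

Step 5
Reactants: 9 3-hydroxy-5-methoxy-4,4,6-trimethyl-2-[(3S)-4-methyl-1-(triisopropylsilyl)pent-1-yn-3-yl]cyclohexa-2,5-dien-1-one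
Product: 10 3-(benzyloxy)-5-methoxy-4,4,6-trimethyl-2-[(3S)-4-methyl-1-(triisopropylsilyl)pent-1-yn-3-yl]cyclohexa-2,5-dien-1-one
Conditions: BnBr, Cs2CO3, DMF, 0 °C → rt
Reagents that add atoms: benzyl bromide, BrCc1ccccc1
Why: Williamson O-alkylation of the caesium enolate of a 2-substituted 1,3-dione, where the branched C2 substituent blocks C-alkylation and the still-silylated alkyne cannot be attacked by the enolate oxygen.

Step 6
Reactants: 10 3-(benzyloxy)-5-methoxy-4,4,6-trimethyl-2-[(3S)-4-methyl-1-(triisopropylsilyl)pent-1-yn-3-yl]cyclohexa-2,5-dien-1-one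
Product: 11 3-(benzyloxy)-5-methoxy-4,4,6-trimethyl-2-[(3R)-4-methylpent-1-yn-3-yl]cyclohexa-2,5-dien-1-one
Conditions: Bu4NF, THF, 0 °C; then H2O
Reagents that add atoms: none
Why: Fluoride-induced protodesilylation of an alkynylsilane, run cold and briefly so that the propargylic centre is not touched (the descriptor changes from S to R only because the silicon is lost).

Step 7
Reactants: 11 3-(benzyloxy)-5-methoxy-4,4,6-trimethyl-2-[(3R)-4-methylpent-1-yn-3-yl]cyclohexa-2,5-dien-1-one
Product: 14 3-(benzyloxy)-5-methoxy-4,4,6-trimethyl-2-[(3R)-4-methyl-1-(triisopropylsilyloxy)pent-1-yn-3-yl]cyclohexa-2,5-dien-1-one, via lithium acetylide 12 (not isolated), via lithium ynolate 13 (not isolated)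
Conditions: LiN(SiMe3)2 (2.2 equiv), THF, −78 °C; t-BuOOH (1.05 equiv), −78 → 0 °C; iPr3SiOTf, −78 → 0 °C
Reagents that add atoms: tert-butyl hydroperoxide, CC(C)(C)OO; triisopropylsilyl trifluoromethanesulfonate, CC(C)[Si](OS(=O)(=O)C(F)(F)F)(C(C)C)C(C)C
Why: Oxidation of a lithium acetylide by LiOOt-Bu to the lithium ynolate and O-silylation with the silyl triflate, the established preparation of triisopropylsiloxyalkynes from terminal alkynes, with the amide base chosen because it does not add to the fully substituted dienone.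

Step 8
Reactants: 15 1-ethoxyprop-1-yne; 16 ketene
Product: 17 3-ethoxy-2-methylcyclobut-2-en-1-one
Conditions: CH2Cl2, −20 → 0 °C
Reagents that add atoms: none
Why: Thermal [2+2] cycloaddition of ketene with an ynol ether, in which the nucleophilic methyl-bearing alkyne carbon bonds to the ketene carbonyl carbon and so places methyl at C2 and ethoxy at C3.

Step 9
Reactants: 17 3-ethoxy-2-methylcyclobut-2-en-1-one
Product: 18 3-hydroxy-2-methylcyclobut-2-en-1-one (enol of 2-methylcyclobutane-1,3-dione)
Conditions: 1 M HCl, THF, 0 °C → rt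
Reagents that add atoms: water, O
Why: Acid hydrolysis of a vinylogous ester by addition–elimination of water, giving the dione as its stable, acidic enol.

Step 10
Reactants: 18 3-hydroxy-2-methylcyclobut-2-en-1-one
Product: 19 3-(benzyloxy)-2-methylcyclobut-2-en-1-one
Conditions: BnOH, PPh3, DIAD, THF, 0 °C → rt
Reagents that add atoms: benzyl alcohol, OCc1ccccc1
Why: Mitsunobu O-alkylation of a strongly acidic enol under neutral conditions, which avoids the nucleophilic ring opening that acid or alkoxide could cause in the strained dione.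

Step 11
Reactants: 14 3-(benzyloxy)-5-methoxy-4,4,6-trimethyl-2-[(3R)-4-methyl-1-(triisopropylsilyloxy)pent-1-yn-3-yl]cyclohexa-2,5-dien-1-one; 19 3-(benzyloxy)-2-methylcyclobut-2-en-1-one
Product: 23 3-(benzyloxy)-2-{(1R)-1-[4-(benzyloxy)-6-hydroxy-3-methyl-2-(triisopropylsilyloxy)phenyl]-2-methylpropyl}-5-methoxy-4,4,6-trimethylcyclohexa-2,5-dien-1-one, via vinylketene 20 (not isolated), via vinylcyclobutenone 21 (not isolated), via dienylketene 22 (not isolated)
Conditions: 19 (1.5 equiv), toluene, 110 °C, sealed tube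
Reagents that add atoms: none
Why: Proposed new method: heat opens cyclobutenone 19 by 4π-electrocyclic cleavage to vinylketene 20, which adds [2+2] to siloxyalkyne 14 so that the oxygen-free alkyne carbon (future C8) bonds to the ketene carbonyl carbon (future C8a) and the oxygenated carbon (C7) to the ketene α-carbon (C6), giving 21; a second 4π opening gives dienylketene 22, and ring B closes by a thermally allowed disrotatory 6π-electrocyclisation between C8a and C4a followed by tautomerisation to the phenol. The closest known reaction type is the Danheiser benzannulation of 3-alkyl- and 3-arylcyclobutenones with triisopropylsiloxyalkynes to resorcinol monosilyl ethers; untested here is a 3-alkoxycyclobutenone (a vinylogous ester that should open more reluctantly) paired with an α-branched siloxyalkyne, which would extend the pattern to a phloroglucinol. No stereocentre is created, and the propargylic methine of 14 takes part in no bond change, so the neutral thermal conditions should leave it intact. The step needs a single regiochemistry in the [2+2] event, and this is secured by the polarisation of the siloxyalkyne (nucleophilic at the carbon β to oxygen) against the electrophilic ketene carbon, so that OH falls on C8a, OSi on C7, methyl on C6, OBn on C5 and H on C4a; the bulky ortho substituent should also shield the new phenol from acylation by excess ketene.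

Step 12
Reactants: 23 ring B phenol; 24 methyl (R)-3-hydroxy-3-phenylpropanoate
Product: 25 methyl (3S)-3-{5-(benzyloxy)-2-[(1R)-1-(2-(benzyloxy)-4-methoxy-3,3,5-trimethyl-6-oxocyclohexa-1,4-dien-1-yl)-2-methylpropyl]-4-methyl-3-(triisopropylsilyloxy)phenoxy}-3-phenylpropanoate
Conditions: 24 (1.5 equiv), PPh3, DIAD, toluene, 0 °C → rt
Reagents that add atoms: none
Why: Mitsunobu etherification of the only free phenol with a secondary benzylic alcohol, an SN2 displacement of the oxyphosphonium ion that inverts the (R)-carbinol to the (S)-ether and thereby sets C2.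

Step 13
Reactants: 25 Mitsunobu ether methyl ester
Product: 26 (3S)-3-{5-(benzyloxy)-2-[(1R)-1-(2-(benzyloxy)-4-methoxy-3,3,5-trimethyl-6-oxocyclohexa-1,4-dien-1-yl)-2-methylpropyl]-4-methyl-3-(triisopropylsilyloxy)phenoxy}-3-phenylpropanoic acid
Conditions: LiOH, THF/H2O, 0 °C; then 1 M HCl to pH 4
Reagents that add atoms: lithium hydroxide, [Li+].[OH-]
Why: Saponification of an unhindered methyl ester, kept cold so that β-elimination of the aryloxide does not compete, while the doubly flanked aryl silyl ether and the hindered benzyl enol ether should resist hydroxide.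

Step 14
Reactants: 26 aryloxy acid
Product: 28 (2S)-5-(benzyloxy)-8-[(1R)-1-(2-(benzyloxy)-4-methoxy-3,3,5-trimethyl-6-oxocyclohexa-1,4-dien-1-yl)-2-methylpropyl]-6-methyl-2-phenyl-7-(triisopropylsilyloxy)-2,3-dihydro-4H-chromen-4-one, via mixed anhydride 27 (not isolated)
Conditions: (CF3CO)2O, CH2Cl2, 0 °C → rt
Reagents that add atoms: none
Why: Intramolecular Friedel–Crafts acylation through the mixed trifluoroacetic anhydride, closing the six-membered ring C at C4a, the only unsubstituted and triply oxygen-activated position of ring B, under activation too mild to acylate the phenyl ring or ionise the C2–O bond.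

Step 15
Reactants: 28 protected flavanone
Product: 29 (2S)-5-(benzyloxy)-8-[(1R)-1-(2-(benzyloxy)-4-methoxy-3,3,5-trimethyl-6-oxocyclohexa-1,4-dien-1-yl)-2-methylpropyl]-7-hydroxy-6-methyl-2-phenyl-2,3-dihydro-4H-chromen-4-one
Conditions: HF·pyridine, THF, 0 °C → rt
Reagents that add atoms: none
Why: Fluoride cleavage of the aryl silyl ether under weakly acidic conditions, chosen over basic fluoride so that the flavanone cannot open to the chalcone and lose its C2 configuration.

Step 16
Reactants: 29 7-hydroxy flavanone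
Product: 30 (2S)-5,7-dihydroxy-8-[(1R)-1-(2-hydroxy-4-methoxy-3,3,5-trimethyl-6-oxocyclohexa-1,4-dien-1-yl)-2-methylpropyl]-6-methyl-2-phenyl-2,3-dihydro-4H-chromen-4-one (target CNP0320113.1)
Conditions: H2 (1 atm), 10% Pd/C, EtOAc, rt
Reagents that add atoms: none
Why: Hydrogenolysis of the aryl benzyl ether and the benzyl enol ether, which should be faster than reduction of the tetrasubstituted push–pull alkenes of ring A or cleavage of the flavanone C2–O bond if the reaction is stopped at full debenzylation.

**Compound list**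

1 | methyl 2,6-dihydroxy-4-methoxybenzoate | COC(=O)c1c(O)cc(OC)cc1O | starting material
2 | methyl 2-hydroxy-4-methoxy-3,3,5-trimethyl-6-oxocyclohexa-1,4-diene-1-carboxylate | COC(=O)C1=C(O)C(C)(C)C(OC)=C(C)C1=O | intermediate
3 | 2-hydroxy-4-methoxy-3,3,5-trimethyl-6-oxocyclohexa-1,4-diene-1-carboxylic acid | OC(=O)C1=C(O)C(C)(C)C(OC)=C(C)C1=O | intermediate (not isolated)
4 | 3-hydroxy-5-methoxy-4,4,6-trimethylcyclohexa-2,5-dien-1-one (ring A enol) | COC1=C(C)C(=O)C=C(O)C1(C)C | intermediate
5 | isobutyraldehyde | CC(C)C=O | starting material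
6 | 3-hydroxy-5-methoxy-4,4,6-trimethyl-2-[2-methyl-1-(piperidin-1-yl)propyl]cyclohexa-2,5-dien-1-one (racemic Mannich base) | COC1=C(C)C(=O)C(C(C(C)C)N2CCCCC2)=C(O)C1(C)C | intermediate (not isolated)
7 | 5-methoxy-4,6,6-trimethyl-2-(2-methylpropylidene)cyclohex-4-ene-1,3-dione (E/Z mixture) | COC1=C(C)C(=O)C(=CC(C)C)C(=O)C1(C)C | intermediate
8 | (triisopropylsilyl)acetylene | C#C[Si](C(C)C)(C(C)C)C(C)C | starting material
9 | 3-hydroxy-5-methoxy-4,4,6-trimethyl-2-[(3S)-4-methyl-1-(triisopropylsilyl)pent-1-yn-3-yl]cyclohexa-2,5-dien-1-one | COC1=C(C)C(=O)C([C@@H](C#C[Si](C(C)C)(C(C)C)C(C)C)C(C)C)=C(O)C1(C)C | intermediate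
10 | 3-(benzyloxy)-5-methoxy-4,4,6-trimethyl-2-[(3S)-4-methyl-1-(triisopropylsilyl)pent-1-yn-3-yl]cyclohexa-2,5-dien-1-one | COC1=C(C)C(=O)C([C@@H](C#C[Si](C(C)C)(C(C)C)C(C)C)C(C)C)=C(OCc2ccccc2)C1(C)C | intermediate
11 | 3-(benzyloxy)-5-methoxy-4,4,6-trimethyl-2-[(3R)-4-methylpent-1-yn-3-yl]cyclohexa-2,5-dien-1-one | COC1=C(C)C(=O)C([C@@H](C#C)C(C)C)=C(OCc2ccccc2)C1(C)C | intermediate
12 | lithium acetylide of 11 | COC1=C(C)C(=O)C([C@@H](C#C[Li])C(C)C)=C(OCc2ccccc2)C1(C)C | intermediate (not isolated)
13 | lithium ynolate derived from 11 (lithium 3-[ring A]-4-methylpent-1-yn-1-olate, configuration retained) | COC1=C(C)C(=O)C([C@@H](C#CO[Li])C(C)C)=C(OCc2ccccc2)C1(C)C | intermediate (not isolated)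
14 | 3-(benzyloxy)-5-methoxy-4,4,6-trimethyl-2-[(3R)-4-methyl-1-(triisopropylsilyloxy)pent-1-yn-3-yl]cyclohexa-2,5-dien-1-one (siloxyalkyne) | COC1=C(C)C(=O)C([C@@H](C#CO[Si](C(C)C)(C(C)C)C(C)C)C(C)C)=C(OCc2ccccc2)C1(C)C | intermediate
15 | 1-ethoxyprop-1-yne | CCOC#CC | starting material
16 | ketene (from pyrolysis of acetone, used at once) | C=C=O | starting material
17 | 3-ethoxy-2-methylcyclobut-2-en-1-one | CCOC1=C(C)C(=O)C1 | intermediate
18 | 3-hydroxy-2-methylcyclobut-2-en-1-one | CC1=C(O)CC1=O | intermediate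
19 | 3-(benzyloxy)-2-methylcyclobut-2-en-1-one | CC1=C(OCc2ccccc2)CC1=O | intermediate
20 | 3-(benzyloxy)-2-methylbuta-1,3-dien-1-one (vinylketene) | C=C(OCc1ccccc1)C(C)=C=O | intermediate (not isolated)
21 | 4-[1-(benzyloxy)ethenyl]-4-methyl-3-(triisopropylsilyloxy)cyclobut-2-en-1-one bearing at C2 the ring A methine unit of 14 (methine configuration retained, C4 epimers) | COC1=C(C)C(=O)C([C@@H](C2=C(O[Si](C(C)C)(C(C)C)C(C)C)C(C)(C(=C)OCc3ccccc3)C2=O)C(C)C)=C(OCc2ccccc2)C1(C)C | intermediate (not isolated)
22 | dienylketene O=C=C(R)–C(OSi(i-Pr)3)=C(CH3)–C(OBn)=CH2, R = ring A methine unit of 14, ketenyl and vinyl groups cis | COC1=C(C)C(=O)C([C@@H](C(=C=O)/C(O[Si](C(C)C)(C(C)C)C(C)C)=C(C)\C(=C)OCc2ccccc2)C(C)C)=C(OCc2ccccc2)C1(C)C | intermediate (not isolated)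
23 | 3-(benzyloxy)-2-{(1R)-1-[4-(benzyloxy)-6-hydroxy-3-methyl-2-(triisopropylsilyloxy)phenyl]-2-methylpropyl}-5-methoxy-4,4,6-trimethylcyclohexa-2,5-dien-1-one (ring B phenol) | COC1=C(C)C(=O)C([C@@H](c2c(O[Si](C(C)C)(C(C)C)C(C)C)c(C)c(OCc3ccccc3)cc2O)C(C)C)=C(OCc2ccccc2)C1(C)C | intermediate
24 | methyl (R)-3-hydroxy-3-phenylpropanoate | COC(=O)C[C@@H](O)c1ccccc1 | starting material
25 | methyl (3S)-3-{5-(benzyloxy)-2-[(1R)-1-(2-(benzyloxy)-4-methoxy-3,3,5-trimethyl-6-oxocyclohexa-1,4-dien-1-yl)-2-methylpropyl]-4-methyl-3-(triisopropylsilyloxy)phenoxy}-3-phenylpropanoate | COC1=C(C)C(=O)C([C@@H](c2c(O[Si](C(C)C)(C(C)C)C(C)C)c(C)c(OCc3ccccc3)cc2O[C@H](c2ccccc2)CC(=O)OC)C(C)C)=C(OCc2ccccc2)C1(C)C | intermediate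
26 | (3S)-3-{5-(benzyloxy)-2-[(1R)-1-(2-(benzyloxy)-4-methoxy-3,3,5-trimethyl-6-oxocyclohexa-1,4-dien-1-yl)-2-methylpropyl]-4-methyl-3-(triisopropylsilyloxy)phenoxy}-3-phenylpropanoic acid | COC1=C(C)C(=O)C([C@@H](c2c(O[Si](C(C)C)(C(C)C)C(C)C)c(C)c(OCc3ccccc3)cc2O[C@H](c2ccccc2)CC(=O)O)C(C)C)=C(OCc2ccccc2)C1(C)C | intermediate
27 | mixed anhydride of 26 with trifluoroacetic acid | COC1=C(C)C(=O)C([C@@H](c2c(O[Si](C(C)C)(C(C)C)C(C)C)c(C)c(OCc3ccccc3)cc2O[C@H](c2ccccc2)CC(=O)OC(=O)C(F)(F)F)C(C)C)=C(OCc2ccccc2)C1(C)C | intermediate (not isolated)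
28 | (2S)-5-(benzyloxy)-8-[(1R)-1-(2-(benzyloxy)-4-methoxy-3,3,5-trimethyl-6-oxocyclohexa-1,4-dien-1-yl)-2-methylpropyl]-6-methyl-2-phenyl-7-(triisopropylsilyloxy)-2,3-dihydro-4H-chromen-4-one | COC1=C(C)C(=O)C([C@@H](c2c(O[Si](C(C)C)(C(C)C)C(C)C)c(C)c(OCc4ccccc4)c3c2O[C@H](c2ccccc2)CC3=O)C(C)C)=C(OCc2ccccc2)C1(C)C | intermediate
29 | (2S)-5-(benzyloxy)-8-[(1R)-1-(2-(benzyloxy)-4-methoxy-3,3,5-trimethyl-6-oxocyclohexa-1,4-dien-1-yl)-2-methylpropyl]-7-hydroxy-6-methyl-2-phenyl-2,3-dihydro-4H-chromen-4-one | COC1=C(C)C(=O)C([C@@H](c2c(O)c(C)c(OCc4ccccc4)c3c2O[C@H](c2ccccc2)CC3=O)C(C)C)=C(OCc2ccccc2)C1(C)C | intermediate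
30 | (2S)-5,7-dihydroxy-8-[(1R)-1-(2-hydroxy-4-methoxy-3,3,5-trimethyl-6-oxocyclohexa-1,4-dien-1-yl)-2-methylpropyl]-6-methyl-2-phenyl-2,3-dihydro-4H-chromen-4-one | COC1=C(C)C(=O)C([C@@H](c2c(O)c(C)c(O)c3c2O[C@H](c2ccccc2)CC3=O)C(C)C)=C(O)C1(C)C | target

**Step count and risks**

Total step count: 16. Longest linear sequence: 13 steps (steps 1–7, then 11–16); steps 8–10 form the cyclobutenone branch.

Steps most likely to fail:

1. Step 11 (the new method). The alkoxy-stabilised cyclobutenone may open too slowly below the temperature at which the siloxyalkyne rearranges to a silylketene. The vinylketene may also be consumed by dimerisation or by acylating the product phenol instead of adding to the hindered alkyne. Fallback with known chemistry, setting out from 7 and returning at 30: commercial 2-methylphloroglucinol is cinnamoylated and cyclised (cinnamoyl chloride, AlCl3, PhNO2) to racemic 5,7-dihydroxy-6-methylflavanone F1, from which the 8-methyl regioisomer 5,7-dihydroxy-8-methylflavanone F2 is removed by chromatography. F1 is resolved on a chiral stationary phase to (2S)-5,7-dihydroxy-6-methylflavanone F3. F3 is then added through C8, its only free nucleophilic ring position, to the alkylidene 7 in THF at rt; this is the Michael coupling well established between acylphloroglucinols and isobutylidene β-triketones. It gives 30 together with its (1S)-methine epimer F4, and the two diastereomers are separated by chromatography.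

2. Step 4. The acidic diketone product may hold the rhodium as a diketonate and stall turnover, the acceptor may tautomerise to its dienol before addition, and discrimination between the faces of the β-carbon may be poor. Fallback, setting out from 7 and returning at 9: non-selective 1,4-addition of the alkynylalane prepared from 8 (n-BuLi, then Me2AlCl, toluene/THF, −40 °C) gives the racemic adduct 3-hydroxy-5-methoxy-4,4,6-trimethyl-2-[4-methyl-1-(triisopropylsilyl)pent-1-yn-3-yl]cyclohexa-2,5-dien-1-one F5, which is resolved by preparative chromatography on a chiral stationary phase to give 9.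

3. Step 12. Etherification of the hindered, weakly acidic phenol may be slow, so that elimination of the activated alcohol to methyl cinnamate takes over, and partial ionisation of the benzylic oxyphosphonium ion may erode the inversion. Fallback, setting out from 23 and returning at 28: the phenol is acylated (cinnamoyl chloride, Et3N, DMAP, CH2Cl2) to the aryl cinnamate F6. A photochemical Fries shift to C4a (hν 300 nm, benzene) gives the 2'-hydroxychalcone F7. Oxa-Michael cyclisation (NaOAc, EtOH, reflux) then gives 28 and its (2R)-epimer F8; these are diastereomers, are separated by chromatography, and F8 is recycled through base-mediated ring opening and reclosure.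

Further compounds
F1 | step 11 | racemic 5,7-dihydroxy-6-methyl-2-phenyl-2,3-dihydro-4H-chromen-4-one | Cc1c(O)cc2OC(c3ccccc3)CC(=O)c2c1O
F2 | step 11 | racemic 5,7-dihydroxy-8-methyl-2-phenyl-2,3-dihydro-4H-chromen-4-one | Cc1c(O)cc(O)c2C(=O)CC(c3ccccc3)Oc12
F3 | step 11 | (2S)-5,7-dihydroxy-6-methyl-2-phenyl-2,3-dihydro-4H-chromen-4-one | Cc1c(O)cc2O[C@H](c3ccccc3)CC(=O)c2c1O
F4 | step 11 | (2S)-5,7-dihydroxy-8-[(1S)-1-(2-hydroxy-4-methoxy-3,3,5-trimethyl-6-oxocyclohexa-1,4-dien-1-yl)-2-methylpropyl]-6-methyl-2-phenyl-2,3-dihydro-4H-chromen-4-one | COC1=C(C)C(=O)C([C@H](c2c(O)c(C)c(O)c3c2O[C@H](c2ccccc2)CC3=O)C(C)C)=C(O)C1(C)C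
F5 | step 4 | racemic 3-hydroxy-5-methoxy-4,4,6-trimethyl-2-[4-methyl-1-(triisopropylsilyl)pent-1-yn-3-yl]cyclohexa-2,5-dien-1-one | COC1=C(C)C(=O)C(C(C#C[Si](C(C)C)(C(C)C)C(C)C)C(C)C)=C(O)C1(C)C
F6 | step 12 | (E)-cinnamate ester of phenol 23 | COC1=C(C)C(=O)C([C@@H](c2c(O[Si](C(C)C)(C(C)C)C(C)C)c(C)c(OCc3ccccc3)cc2OC(=O)/C=C/c2ccccc2)C(C)C)=C(OCc2ccccc2)C1(C)C
F7 | step 12 | 2'-hydroxychalcone: 23 carrying an (E)-cinnamoyl group at C4a of ring B | COC1=C(C)C(=O)C([C@@H](c2c(O[Si](C(C)C)(C(C)C)C(C)C)c(C)c(OCc3ccccc3)c(C(=O)/C=C/c3ccccc3)c2O)C(C)C)=C(OCc2ccccc2)C1(C)C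
F8 | step 12 | (2R)-epimer of 28 | COC1=C(C)C(=O)C([C@@H](c2c(O[Si](C(C)C)(C(C)C)C(C)C)c(C)c(OCc4ccccc4)c3c2O[C@@H](c2ccccc2)CC3=O)C(C)C)=C(OCc2ccccc2)C1(C)C
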